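Wednesday's run is what I have to go on for oak, birch and ash, three flasks with its charges but half its precatalyst, at the temperatures set out here.

in all of them: starting material 0.50 mM

| run | second substrate | partner | precatalyst | temperature | remark | time |
|---|---|---|---|---|---|---|
| Wednesday's | 0.50 mM | 0.35 mM | 0.50 µM | 40 °C | run made earlier |  |
| oak | 0.500 mM | 0.350 mM | 0.25 µM | 40 °C |  | 6.0 min |
| birch | 0.500 mM | 0.350 mM | 0.25 µM | 25 °C |  | 6.0 min |
| ash | 0.500 mM | 0.350 mM | 0.25 µM |  | at 40 °C until 2.0 min, from then on at 25 °C | 6.0 min |

- Wednesday's (time / s: target / %): 10.0: 41.6; 12.0: 43.6; 20.0: 52.6; 30.0: 57.3; 50.0: 57.1; 80.0: 57.6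

(standard deviation of a reading: 0.5 percentage points)

1. which flask leads in amount of target, in percent of the starting material charged ("all alike" within 1.5 percentage points) (oak / birch / ash / all alike)
2. how much target is there at the end, in percent of the starting material charged: oak
3. how much target is there at the end, in percent of the starting material charged: birch
4. how much target is there at the end, in percent of the starting material charged: ash

- what was read earlier has a scatter of 0.5 percentage points, one standard deviation
- the earlier runs do not show what temperature does; that part of a forecast is a guess
- no earlier run changes the charge of precatalyst; that part of a forecast is a guess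

Wednesday's readings of target from 30.0 s to 80.0 s lie within 0.5 percentage points of each other, which is no more than the scatter of one reading can hide, and the last of them is 57.6%, while the partner charged, at one partner per target, allows 70.0%. So I fold that last reading and the charges into one number, φ = 0.823, the partner yield, meaning target formed per partner charged, a reading that carries the scatter. It says that 17.7% of the partner goes elsewhere, and this correction is what I carry, taking the partner as the limiting reagent, so that target in percent of starting material is φ times the charge of partner over the charge of starting material.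

If the time to reach this level, which I put at 50.0 s for Wednesday's run to allow for the scatter, goes inversely with the precatalyst, oak needs 100 s, which is shorter than its 6.0 min and shorter than the 2.0 min that ash spends hot, so I give oak and ash 57.6%. One number serves only as far as φ stays put, and Wednesday's run, at one temperature and one charge of precatalyst, cannot test that, so giving birch the same figure is my guess, and I expect the three flasks within 1.5 points of each other.

The forecast says 55% for oak, 56% for birch and 55% for ash, each lower than my figure, with “birch perhaps slightly higher through better selectivity”, and it calls the lead all alike, as I do.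

The flasks give 57.8% in oak, 61.6% in birch and 57.8% in ash, so birch leads, on this scheme:

    starting material + free catalyst ⇌ catalyst intermediate A (K = 6700 M⁻¹, k = 4.60 × 10⁶ M⁻¹ s⁻¹, Ea = 22.0 kJ mol⁻¹, ΔH = −52.0 kJ mol⁻¹)
    partner + catalyst intermediate A → free catalyst + target (k = 6.20 × 10⁵ M⁻¹ s⁻¹, Ea = 9.00 kJ mol⁻¹)
    second substrate + free catalyst ⇌ catalyst intermediate B (K = 3500 M⁻¹, k = 3.20 × 10⁵ M⁻¹ s⁻¹, Ea = 15.0 kJ mol⁻¹, ΔH = −37.0 kJ mol⁻¹)
    partner + catalyst intermediate B → free catalyst + second product (k = 91000 M⁻¹ s⁻¹, Ea = 15.0 kJ mol⁻¹)
    partner + precatalyst → free catalyst + spent reagent (k = 840 M⁻¹ s⁻¹, Ea = 38.0 kJ mol⁻¹)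
    partner + free catalyst + target → free catalyst + over-reaction product (k = 6.50 × 10⁷ M⁻² s⁻¹, Ea = 9.00 kJ mol⁻¹)
    2 starting material → homo dimer (k = 0.0560 M⁻¹ s⁻¹, Ea = 49.0 kJ mol⁻¹)
    (constants at 25 °C)

Oak's partner yield comes to 0.826, where 0.823 was read, and birch's comes to 0.881, with less second product in birch at 6.00 min, 0.0356 mM against oak's 0.0475 mM. A neighbour of birch charged with 0.14 mM of partner should then hold 24.7% target by birch's yield, and it holds 25.6%.

(Readings and results are simulated with constants of no real substance, noise included.)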